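**Retrosynthetic overview**
1. The target is a (2S)-flavanone (ring A = benzo ring, ring C = pyranone, ring B = 2-aryl) whose ring B is fused to a (3S)-3-hydroxy-2,2-dimethyl-dihydropyran (ring D). The last disconnection is three benzyl ethers.
2. Ring C is disconnected at C2–C3: the flavanone comes from its isomer, a 2-aryl-4-methylene-4H-1,3-benzodioxine (a temporary 1,3-dioxine ring), by a chiral-acid-catalysed O-to-C shift of the Petasis–Ferrier type.
3. Enabling feature: C2 carries O1 of ring C and sits, through ring B, para to the ether oxygen of ring D, so a cation at C2 is both an aryloxocarbenium ion and a para-quinone-methide oxonium ion. C3 is alpha to the C4 carbonyl, so it is an enol carbon. Ionising one acetal C–O bond releases both partners, still tethered through ring A.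
4. The vinyl acetal comes from methylenation of a 2-aryl-1,3-benzodioxin-4-one, made by acetal union of 4-(benzyloxy)salicylic acid (ring A) with the ring B/D aldehyde.
5. The ring B/D aldehyde comes from an aryl propargyl ether (Claisen route to the chromene), asymmetric epoxidation and hydride opening. Order of ring formation: ring D, then the temporary dioxine, then ring C.

Key step: step 13

Assumption: the descriptors read from the SMILES are (2S) at C2 of ring C and (3S) at the carbinol carbon of ring D. The sense of induction of the chiral acid in step 13 cannot be predicted with confidence, so the catalyst enantiomer that gives the (2S) product is the one to use.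

**Route**

Step 1
Reactants: 1 2-(benzyloxy)phenol
Product: 2 2-(benzyloxy)-4-bromophenol
Conditions: NBS, MeCN, 0 °C
Reagents that add atoms: N-bromosuccinimide, O=C1CCC(=O)N1Br
Why: electrophilic aromatic bromination should go para to the free hydroxyl group, the stronger director, which places bromine on the carbon that becomes C6 of the chroman.

Step 2
Reactants: 2 2-(benzyloxy)-4-bromophenol; 3 3-chloro-3-methylbut-1-yne
Product: 4 2-(benzyloxy)-4-bromo-1-[(2-methylbut-3-yn-2-yl)oxy]benzene
Conditions: K2CO3, KI, CuI (cat.), acetone, reflux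
Reagents that add atoms: none
Why: copper-assisted O-alkylation of a phenoxide with a tertiary propargylic chloride is the standard entry to aryl 1,1-dimethylpropargyl ethers.

Step 3
Reactants: 4 2-(benzyloxy)-4-bromo-1-[(2-methylbut-3-yn-2-yl)oxy]benzene
Product: 7 8-(benzyloxy)-6-bromo-2,2-dimethyl-2H-chromene, via ortho-allenylphenol 5 (not isolated), via ortho-quinone methide 6 (not isolated)
Conditions: PhNEt2, 190 °C
Reagents that add atoms: none
Why: aromatic propargyl Claisen rearrangement to the only free ortho position, followed by 1,5-hydrogen shift and oxa-6π electrocyclisation, should close ring D as the 2,2-dimethylchromene.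

Step 4
Reactants: 7 8-(benzyloxy)-6-bromo-2,2-dimethyl-2H-chromene
Product: 8 (3S,4S)-8-(benzyloxy)-6-bromo-3,4-epoxy-2,2-dimethylchromane
Conditions: (S,S)-N,N′-bis(3,5-di-tert-butylsalicylidene)-1,2-cyclohexanediaminomanganese chloride (cat., trivalent manganese), aq. NaOCl, 4-phenylpyridine N-oxide, CH2Cl2, 0 °C
Reagents that add atoms: sodium hypochlorite, [Na+].[O-]Cl
Why: Jacobsen–Katsuki epoxidation, for which 2,2-dimethylchromenes are a privileged substrate class; the (S,S)-catalyst should deliver oxygen to the face that gives the (3S,4S)-epoxide, which sets the carbinol stereocentre of ring D.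

Step 5
Reactants: 8 (3S,4S)-8-(benzyloxy)-6-bromo-3,4-epoxy-2,2-dimethylchromane
Product: 9 (3S)-8-(benzyloxy)-6-bromo-2,2-dimethyl-3,4-dihydro-2H-chromen-3-ol
Conditions: LiAlH4, THF, 0 °C
Reagents that add atoms: none
Why: hydride should open the epoxide by SN2 attack at the benzylic C4, C3 being shielded by the adjacent quaternary carbon, so the C3–O bond and its (S) configuration are untouched.

Step 6
Reactants: 9 (3S)-8-(benzyloxy)-6-bromo-2,2-dimethyl-3,4-dihydro-2H-chromen-3-ol
Product: 10 (3S)-3,8-bis(benzyloxy)-6-bromo-2,2-dimethyl-3,4-dihydro-2H-chromene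
Conditions: NaH, BnBr, Bu4NI (cat.), DMF, 0 °C to rt
Reagents that add atoms: benzyl bromide, BrCc1ccccc1
Why: Williamson etherification of the secondary alkoxide gives a protecting group that tolerates organolithium, Lewis acid and titanium reagents and leaves with the other benzyl groups at the end.

Step 7
Reactants: 10 (3S)-3,8-bis(benzyloxy)-6-bromo-2,2-dimethyl-3,4-dihydro-2H-chromene
Product: 12 (3S)-3,8-bis(benzyloxy)-2,2-dimethyl-3,4-dihydro-2H-chromene-6-carbaldehyde, via aryllithium 11 (not isolated)
Conditions: n-BuLi, THF, −78 °C; DMF; then H2O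
Reagents that add atoms: N,N-dimethylformamide, CN(C)C=O
Why: bromine–lithium exchange is faster than any benzylic deprotonation at −78 °C, and formylation of the aryllithium with DMF gives the aldehyde whose carbon becomes C2 of ring C.

Step 8
Reactants: 13 methyl 2,4-dihydroxybenzoate
Product: 14 methyl 4-(benzyloxy)-2-hydroxybenzoate
Conditions: BnBr, K2CO3, acetone, reflux
Reagents that add atoms: benzyl bromide, BrCc1ccccc1
Why: Williamson etherification should be selective for the 4-hydroxyl group, because the 2-hydroxyl group is held in a hydrogen bond to the ester carbonyl.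

Step 9
Reactants: 14 methyl 4-(benzyloxy)-2-hydroxybenzoate
Product: 15 4-(benzyloxy)-2-hydroxybenzoic acid
Conditions: LiOH, THF/MeOH/H2O, 50 °C; then aq. HCl
Reagents that add atoms: lithium hydroxide (its oxygen ends in the carboxyl group), [Li+].[OH-]
Why: ester saponification gives the free salicylic acid needed for the acetal union.

Step 10
Reactants: 15 4-(benzyloxy)-2-hydroxybenzoic acid
Product: 16 trimethylsilyl 4-(benzyloxy)-2-[(trimethylsilyl)oxy]benzoate
Conditions: (Me3Si)2NH, Me3SiCl (cat.), THF, 60 °C; concentrate, use crude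
Reagents that add atoms: hexamethyldisilazane, C[Si](C)(C)N[Si](C)(C)C
Why: bis-silylation activates both oxygen atoms for acetalisation under aprotic conditions, with volatile ammonia as the only other product.

Step 11
Reactants: 16 trimethylsilyl 4-(benzyloxy)-2-[(trimethylsilyl)oxy]benzoate; 12 (3S)-3,8-bis(benzyloxy)-2,2-dimethyl-3,4-dihydro-2H-chromene-6-carbaldehyde
Product: 17 7-(benzyloxy)-2-[(3S)-3,8-bis(benzyloxy)-2,2-dimethyl-3,4-dihydro-2H-chromen-6-yl]-4H-1,3-benzodioxin-4-one (both epimers at the acetal carbon)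
Conditions: Me3SiOTf (cat.), CH2Cl2, −78 °C; pyridine quench
Reagents that add atoms: none
Why: Lewis-acid-catalysed acetalisation of a bis-silylated hydroxy acid with an aldehyde, the standard route to 1,3-dioxan-4-ones, joins the two halves through a temporary ring; the acetal centre forms unselectively, which is harmless because step 13 erases it.

Step 12
Reactants: 17 7-(benzyloxy)-2-[(3S)-3,8-bis(benzyloxy)-2,2-dimethyl-3,4-dihydro-2H-chromen-6-yl]-4H-1,3-benzodioxin-4-one
Product: 18 7-(benzyloxy)-2-[(3S)-3,8-bis(benzyloxy)-2,2-dimethyl-3,4-dihydro-2H-chromen-6-yl]-4-methylidene-4H-1,3-benzodioxine (both epimers at the acetal carbon)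
Conditions: Cp2TiMe2, toluene/THF, 65 °C, dark; filtration through basic alumina
Reagents that add atoms: dimethyltitanocene Cp2TiMe2 (delivers CH2), C[Ti+2]C.c1cc[cH-]c1.c1cc[cH-]c1
Why: Petasis methylenation converts the lactone carbonyl into the exocyclic enol ether under non-basic conditions that are only weakly Lewis acidic, and the new carbon becomes C3 of ring C.

Step 13
Reactants: 18 7-(benzyloxy)-2-[(3S)-3,8-bis(benzyloxy)-2,2-dimethyl-3,4-dihydro-2H-chromen-6-yl]-4-methylidene-4H-1,3-benzodioxine
Product: 20 (2S)-7-(benzyloxy)-2-[(3S)-3,8-bis(benzyloxy)-2,2-dimethyl-3,4-dihydro-2H-chromen-6-yl]-2,3-dihydro-4H-chromen-4-one, via oxocarbenium-enol ion pair 19 (not isolated)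
Conditions: TRIP [3,3′-bis(2,4,6-triisopropylphenyl)-1,1′-binaphthyl-2,2′-diyl hydrogen phosphate] (10 mol%, of the handedness required for 2S), 4 Å MS, toluene, −40 to 0 °C
Reagents that add atoms: none
Why: Proposed new method: the chiral phosphoric acid protonates the enol-ether oxygen O3 of 18 and the C2–O3 bond ionises, because the cation at C2 is at once an aryloxocarbenium ion (O1) and a para-quinone-methide oxonium ion (through ring B to the ring D oxygen); this leaves the tethered enol of the aryl ketone in ion pair 19 with the chiral phosphate, the enol carbon adds to C2 and the proton returns to the catalyst, an O-to-C 1,3-shift of the Petasis–Ferrier type. The closest known reaction types are the Me2AlCl-promoted Petasis–Ferrier rearrangement of 4-methylene-1,3-dioxanes to tetrahydropyran-4-ones and the chiral-phosphoric-acid-catalysed Petasis–Ferrier-type rearrangement of cyclic vinyl acetals; the change from a 4-methylene-1,3-benzodioxine to a chroman-4-one, and its enantioselective form, are not known. Ring C closes in the 6-(enolendo)-endo-trig mode, with the enol C=C bond and the C2=O1 oxocarbenium bond both inside the new ring. The C2 stereocentre is set by the phosphate, which is hydrogen-bonded to the enol OH and ion-paired with the oxocarbenium ion and so exposes one face of the planar C2; the acetal centre of 18 is erased on ionisation, so both epimers converge, and the remote (3S) centre makes any (2R) product a diastereomer that can be removed. The step needs C-attack instead of return by O-attack (which only regenerates 18), ionisation of C2–O3 in preference to C-protonation of the methylidene group (reversible under dry conditions) and no reopening of the product, which a weak acid, molecular sieves and low temperature should secure.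

Step 14
Reactants: 20 (2S)-7-(benzyloxy)-2-[(3S)-3,8-bis(benzyloxy)-2,2-dimethyl-3,4-dihydro-2H-chromen-6-yl]-2,3-dihydro-4H-chromen-4-one
Product: 21 (2S)-2-[(3S)-3,8-dihydroxy-2,2-dimethyl-3,4-dihydro-2H-chromen-6-yl]-7-hydroxy-2,3-dihydro-4H-chromen-4-one
Conditions: H2 (1 atm), Pd(OH)2/C, EtOAc/MeOH, rt
Reagents that add atoms: none
Why: neutral catalytic hydrogenolysis should remove the two aryl benzyl ethers and the alkyl benzyl ether without touching either stereocentre, since flavanones are configurationally stable in the absence of base.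

**Compound list**
1 | 2-(benzyloxy)phenol | Oc1ccccc1OCc1ccccc1 | starting material
2 | 2-(benzyloxy)-4-bromophenol | Oc1ccc(Br)cc1OCc1ccccc1 | intermediate
3 | 3-chloro-3-methylbut-1-yne | C#CC(C)(C)Cl | starting material
4 | 2-(benzyloxy)-4-bromo-1-[(2-methylbut-3-yn-2-yl)oxy]benzene | C#CC(C)(C)Oc1ccc(Br)cc1OCc1ccccc1 | intermediate
5 | 2-(benzyloxy)-4-bromo-6-(3-methylbuta-1,2-dien-1-yl)phenol (not isolated) | CC(C)=C=Cc1cc(Br)cc(OCc2ccccc2)c1O | intermediate
6 | 2-(benzyloxy)-4-bromo-6-(3-methylbut-2-en-1-ylidene)cyclohexa-2,4-dien-1-one (not isolated) | CC(C)=CC=C1C=C(Br)C=C(OCc2ccccc2)C1=O | intermediate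
7 | 8-(benzyloxy)-6-bromo-2,2-dimethyl-2H-chromene | CC1(C)C=Cc2cc(Br)cc(OCc3ccccc3)c2O1 | intermediate
8 | (3S,4S)-8-(benzyloxy)-6-bromo-3,4-epoxy-2,2-dimethylchromane | CC1(C)Oc2c(OCc3ccccc3)cc(Br)cc2[C@@H]2O[C@H]12 | intermediate
9 | (3S)-8-(benzyloxy)-6-bromo-2,2-dimethyl-3,4-dihydro-2H-chromen-3-ol | CC1(C)Oc2c(OCc3ccccc3)cc(Br)cc2C[C@@H]1O | intermediate
10 | (3S)-3,8-bis(benzyloxy)-6-bromo-2,2-dimethyl-3,4-dihydro-2H-chromene | CC1(C)Oc2c(OCc3ccccc3)cc(Br)cc2C[C@@H]1OCc1ccccc1 | intermediate
11 | [(3S)-3,8-bis(benzyloxy)-2,2-dimethyl-3,4-dihydro-2H-chromen-6-yl]lithium (not isolated) | CC1(C)Oc2c(OCc3ccccc3)cc([Li])cc2C[C@@H]1OCc1ccccc1 | intermediate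
12 | (3S)-3,8-bis(benzyloxy)-2,2-dimethyl-3,4-dihydro-2H-chromene-6-carbaldehyde | CC1(C)Oc2c(OCc3ccccc3)cc(C=O)cc2C[C@@H]1OCc1ccccc1 | intermediate
13 | methyl 2,4-dihydroxybenzoate | COC(=O)c1ccc(O)cc1O | starting material
14 | methyl 4-(benzyloxy)-2-hydroxybenzoate | COC(=O)c1ccc(OCc2ccccc2)cc1O | intermediate
15 | 4-(benzyloxy)-2-hydroxybenzoic acid | OC(=O)c1ccc(OCc2ccccc2)cc1O | intermediate
16 | trimethylsilyl 4-(benzyloxy)-2-[(trimethylsilyl)oxy]benzoate | C[Si](C)(C)OC(=O)c1ccc(OCc2ccccc2)cc1O[Si](C)(C)C | intermediate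
17 | 7-(benzyloxy)-2-[(3S)-3,8-bis(benzyloxy)-2,2-dimethyl-3,4-dihydro-2H-chromen-6-yl]-4H-1,3-benzodioxin-4-one (both acetal epimers) | CC1(C)Oc2c(OCc3ccccc3)cc(C3OC(=O)c4ccc(OCc5ccccc5)cc4O3)cc2C[C@@H]1OCc1ccccc1 | intermediate
18 | 7-(benzyloxy)-2-[(3S)-3,8-bis(benzyloxy)-2,2-dimethyl-3,4-dihydro-2H-chromen-6-yl]-4-methylidene-4H-1,3-benzodioxine (both acetal epimers) | CC1(C)Oc2c(OCc3ccccc3)cc(C3OC(=C)c4ccc(OCc5ccccc5)cc4O3)cc2C[C@@H]1OCc1ccccc1 | intermediate
19 | aryloxocarbenium ion carrying the tethered enol, as ion pair with the phosphate of the catalyst (cation shown, not isolated) | CC1(C)Oc2c(OCc3ccccc3)cc(C=[O+]c3cc(OCc4ccccc4)ccc3C(O)=C)cc2C[C@@H]1OCc1ccccc1 | intermediate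
20 | (2S)-7-(benzyloxy)-2-[(3S)-3,8-bis(benzyloxy)-2,2-dimethyl-3,4-dihydro-2H-chromen-6-yl]-2,3-dihydro-4H-chromen-4-one | CC1(C)Oc2c(OCc3ccccc3)cc([C@@H]3CC(=O)c4ccc(OCc5ccccc5)cc4O3)cc2C[C@@H]1OCc1ccccc1 | intermediate
21 | (2S)-2-[(3S)-3,8-dihydroxy-2,2-dimethyl-3,4-dihydro-2H-chromen-6-yl]-7-hydroxy-2,3-dihydro-4H-chromen-4-one | CC1(C)Oc2c(O)cc([C@@H]3CC(=O)c4ccc(O)cc4O3)cc2C[C@@H]1O | target

**Step count and risks**
Total steps: 14. Longest linear sequence: 11 steps (steps 1–7, then 11–14, from 2-(benzyloxy)phenol).

Steps most likely to fail: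

1. Step 13 (proposed new method). The ion pair may show poor facial discrimination, a non-catalysed racemic rearrangement may compete, or adventitious water may hydrolyse the acetal. The fallback uses known chemistry and forms the C2–aryl bond instead. It sets out from bromide 10: bromine–lithium exchange (n-BuLi, THF, −78 °C), B(OiPr)3 and aqueous acid should give [(3S)-3,8-bis(benzyloxy)-2,2-dimethyl-3,4-dihydro-2H-chromen-6-yl]boronic acid F1. Commercial 7-hydroxy-4H-chromen-4-one is benzylated (BnBr, K2CO3, DMF) to 7-(benzyloxy)-4H-chromen-4-one F2. Asymmetric conjugate addition of the arylboronic acid to the chromone (Pd(OCOCF3)2, divalent palladium, with 4-tert-butyl-2-(pyridin-2-yl)-4,5-dihydrooxazole in the enantiomeric form that gives 2S, NH4PF6, H2O, ClCH2CH2Cl, 60 °C) should then give the protected flavanone, and the fallback comes back to the route at 20.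

2. Step 12. The acylal 17 or the vinyl acetal 18 may ionise prematurely on titanium residues or on the support during purification, leading to racemic rearrangement or hydrolysis. The fallback builds the exocyclic enol ether by base-induced elimination, without a Lewis acid, and also bypasses step 11. It sets out from aldehyde 12. Commercial 1-[4-(benzyloxy)-2-hydroxyphenyl]ethanone is brominated (CuBr2, EtOAc/CHCl3, reflux) to 1-[4-(benzyloxy)-2-hydroxyphenyl]-2-bromoethanone F3. Reduction (NaBH4, CeCl3·7H2O, MeOH, −40 °C) should give 5-(benzyloxy)-2-(2-bromo-1-hydroxyethyl)phenol F4. Acetalisation with 12 (PPTS, 4 Å MS, CH2Cl2) should give 7-(benzyloxy)-2-[(3S)-3,8-bis(benzyloxy)-2,2-dimethyl-3,4-dihydro-2H-chromen-6-yl]-4-(bromomethyl)-4H-1,3-benzodioxine F5. E2 dehydrobromination (KOtBu, THF, 0 °C) then returns to the route at 18.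

3. Step 14. Slow cleavage of the hindered secondary benzyl ether may force long exposure to hydrogen, with hydrogenolytic opening of ring C at the benzylic C2–O1 bond or reduction of the C4 ketone. The fallback replaces reduction by Lewis-acid dealkylation with a cation scavenger: it sets out from 20 (BCl3, pentamethylbenzene, CH2Cl2, −78 °C) and comes back at 21. It makes no new compound (F0).

Further compounds
F1 | step 13 | [(3S)-3,8-bis(benzyloxy)-2,2-dimethyl-3,4-dihydro-2H-chromen-6-yl]boronic acid | CC1(C)Oc2c(OCc3ccccc3)cc(B(O)O)cc2C[C@@H]1OCc1ccccc1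
F2 | step 13 | 7-(benzyloxy)-4H-chromen-4-one | O=c1ccoc2cc(OCc3ccccc3)ccc12
F3 | step 12 | 1-[4-(benzyloxy)-2-hydroxyphenyl]-2-bromoethanone | O=C(CBr)c1ccc(OCc2ccccc2)cc1O
F4 | step 12 | 5-(benzyloxy)-2-(2-bromo-1-hydroxyethyl)phenol (racemic) | OC(CBr)c1ccc(OCc2ccccc2)cc1O
F5 | step 12 | 7-(benzyloxy)-2-[(3S)-3,8-bis(benzyloxy)-2,2-dimethyl-3,4-dihydro-2H-chromen-6-yl]-4-(bromomethyl)-4H-1,3-benzodioxine (mixture of isomers at C2 and C4 of the dioxine) | CC1(C)Oc2c(OCc3ccccc3)cc(C3OC(CBr)c4ccc(OCc5ccccc5)cc4O3)cc2C[C@@H]1OCc1ccccc1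
F0 | step 14 | none | none
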